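**Retrosynthetic overview**

- The target is an open-chain 1,7-diarylheptan-3-one (C1 on ring A, the 4-hydroxy-3-methoxyphenyl ring; C7 on ring B, the 3,4-dihydroxy-5-methoxyphenyl ring). The strategy rests on the unit C4–C5(OH)–C6: three carbons oxygenated only at the central carbon C5, the sole stereocentre (R), lying between the acyl carbon C3 and the benzylic carbon C7.
- This unit is (S)-epichlorohydrin set between two carbon nucleophiles. C3–C4 is cut to a 2-lithio-1,3-dithiane that carries ring A and C1–C3 (an acyl anion equivalent), and C6–C7 to the benzylic Grignard reagent of ring B.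
- The dithiane is made from eugenol (O-benzylation, hydroboration–oxidation, oxidation to the aldehyde, thioacetalisation). The Grignard reagent is made from 5-hydroxyvanillin (dibenzylation, reduction, chlorination, magnesium insertion).
- After the three-component coupling, hydrolysis of the dithiane unveils the C3 ketone and hydrogenolysis frees the three phenols.
- No ring of the target is built: rings A and B are bought, and the dithiane and a transient oxirane are auxiliary rings that are opened again.

Key step: step 9

Remark on the chemistry: Grignard reagent 10 is prepared in its own flask and used as a titrated THF solution, so it is treated as the product of step 8.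

**Route**

Step 1
Reactants: 1 eugenol (4-allyl-2-methoxyphenol)
Product: 2 4-allyl-1-(benzyloxy)-2-methoxybenzene
Conditions: BnBr, K2CO3, acetone, reflux
Reagents that add atoms: benzyl bromide, BrCc1ccccc1
Why: Williamson ether synthesis, in which the phenoxide formed by K2CO3 displaces bromide by SN2 while the allyl group is inert to carbonate base.

Step 2
Reactants: 2 4-allyl-1-(benzyloxy)-2-methoxybenzene
Product: 3 3-[4-(benzyloxy)-3-methoxyphenyl]propan-1-ol
Conditions: 9-BBN, THF, 0 °C → rt; then NaOH, H2O2, H2O, 0 °C → rt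
Reagents that add atoms: hydrogen peroxide, OO
Why: Brown hydroboration–oxidation, in which the bulky borane places boron on the terminal carbon of the monosubstituted alkene and alkaline peroxide converts C–B into C–OH without touching the benzyl ether.

Step 3
Reactants: 3 3-[4-(benzyloxy)-3-methoxyphenyl]propan-1-ol
Product: 4 3-[4-(benzyloxy)-3-methoxyphenyl]propanal
Conditions: TEMPO (10 mol%), PhI(OAc)2, CH2Cl2, rt
Reagents that add atoms: none
Why: TEMPO-catalysed oxoammonium oxidation of a primary alcohol, which stops at the aldehyde in anhydrous CH2Cl2 and should leave the electron-rich arene and the benzyl ether alone.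

Step 4
Reactants: 4 3-[4-(benzyloxy)-3-methoxyphenyl]propanal
Product: 5 2-[2-(4-benzyloxy-3-methoxyphenyl)ethyl]-1,3-dithiane
Conditions: HS(CH2)3SH, BF3·OEt2 (20 mol%), CH2Cl2, 0 °C → rt
Reagents that add atoms: propane-1,3-dithiol, SCCCS
Why: Lewis-acid-catalysed dithioacetalisation of an unhindered aliphatic aldehyde to the six-membered 1,3-dithiane, under which aryl benzyl and methyl ethers are stable.

Step 5
Reactants: 6 5-hydroxyvanillin (3,4-dihydroxy-5-methoxybenzaldehyde)
Product: 7 3,4-bis(benzyloxy)-5-methoxybenzaldehyde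
Conditions: BnBr (2.3 equiv), K2CO3, DMF, 60 °C, N2
Reagents that add atoms: benzyl bromide, BrCc1ccccc1
Why: double Williamson etherification of the catechol, run under nitrogen because the catecholate is air-sensitive, with the aldehyde inert to carbonate.

Step 6
Reactants: 7 3,4-bis(benzyloxy)-5-methoxybenzaldehyde
Product: 8 [3,4-bis(benzyloxy)-5-methoxyphenyl]methanol
Conditions: NaBH4, MeOH/THF, 0 °C
Reagents that add atoms: none
Why: borohydride reduction of an aromatic aldehyde to the benzylic alcohol, chemoselective in the presence of the ethers.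

Step 7
Reactants: 8 [3,4-bis(benzyloxy)-5-methoxyphenyl]methanol
Product: 9 1,2-bis(benzyloxy)-5-(chloromethyl)-3-methoxybenzene
Conditions: SOCl2, DMF (cat.), CH2Cl2, 0 °C → rt
Reagents that add atoms: thionyl chloride, ClS(Cl)=O
Why: chlorodehydroxylation through the chlorosulfite, fast at the electron-rich benzylic carbon at 0 °C, where the HCl formed should not cleave aryl benzyl ethers.

Step 8
Reactants: 9 1,2-bis(benzyloxy)-5-(chloromethyl)-3-methoxybenzene
Product: 10 3,4-bis(benzyloxy)-5-methoxybenzylmagnesium chloride (THF solution, titrated, used directly)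
Conditions: Mg turnings (excess, I2-activated), THF, 0 °C, slow addition of dilute 9
Reagents that add atoms: magnesium, [Mg]
Why: Grignard formation by insertion of magnesium into the benzylic C–Cl bond, with high dilution, low temperature and excess metal keeping the halide concentration low so that Wurtz homocoupling is held back.

Step 9
Reactants: 5 2-[2-(4-benzyloxy-3-methoxyphenyl)ethyl]-1,3-dithiane; 11 (S)-epichlorohydrin [(2S)-2-(chloromethyl)oxirane]; 10 3,4-bis(benzyloxy)-5-methoxybenzylmagnesium chloride
Product: 15 (2R)-1-{2-[2-(4-benzyloxy-3-methoxyphenyl)ethyl]-1,3-dithian-2-yl}-4-[3,4-bis(benzyloxy)-5-methoxyphenyl]butan-2-ol, via lithiated dithiane 12 (not isolated), via chlorohydrin lithium alkoxide 13 (not isolated), via terminal epoxide 14 (not isolated)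
Conditions: n-BuLi (1.0 equiv), THF, −30 °C; 11 (1.1 equiv), −78 °C → rt; then CuI (10 mol%), 10 (1.5 equiv), −30 → 0 °C; aq NH4Cl
Reagents that add atoms: none
Why: n-BuLi removes the C2 proton of 5 (Corey–Seebach polarity reversal), anion 12 opens 11 by SN2 at the unsubstituted epoxide carbon to form C3–C4, alkoxide 13 displaces chloride on warming to give epoxide 14, and the benzylic organocopper species from 10 and catalytic CuI opens 14 by SN2 at its methylene carbon to form C6–C7. The closest known reaction types are the alkylation of 2-lithio-1,3-dithianes with epichlorohydrin to give dithianylmethyl oxiranes and the copper-catalysed opening of terminal epoxides by Grignard reagents, here run in sequence in one flask. No ring of the target is closed; the only ring formed is the transient oxirane of 14, by 3-exo-tet closure (intramolecular Williamson reaction), and it is opened again in the same flask. No stereocentre is created: C5 is the stereocentre of 11, no bond to it is made or broken, and its descriptor changes from S to R only because the former chloromethyl carbon (now C6) and the former epoxide methylene (now C4) exchange CIP rank. The step needs 12 to attack the epoxide methylene rather than displace chloride directly (which would give the enantiomer) and the benzyl reagent to attack the terminal carbon of 14; both should follow from the preference of these carbanions for the strained, unhindered primary epoxide carbon at low temperature. The quaternary dithiane carbon of 14 has no acidic proton to quench the Grignard reagent, and the slight excess of 11 over 12 should prevent a second dithiane anion from opening 14.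

Step 10
Reactants: 15 (2R)-1-{2-[2-(4-benzyloxy-3-methoxyphenyl)ethyl]-1,3-dithian-2-yl}-4-[3,4-bis(benzyloxy)-5-methoxyphenyl]butan-2-ol
Product: 16 (5R)-1-(4-benzyloxy-3-methoxyphenyl)-7-[3,4-bis(benzyloxy)-5-methoxyphenyl]-5-hydroxyheptan-3-one
Conditions: MeI (excess), CaCO3, MeCN/H2O (9:1), 40 °C
Reagents that add atoms: water, O
Why: alkylative hydrolysis of the dithiane, in which S-methylation makes sulfur a leaving group and water captures the thionium ion, while CaCO3 buffers the HI so that the β-hydroxy ketone should neither dehydrate nor undergo retro-aldol cleavage and C5 is untouched.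

Step 11
Reactants: 16 (5R)-1-(4-benzyloxy-3-methoxyphenyl)-7-[3,4-bis(benzyloxy)-5-methoxyphenyl]-5-hydroxyheptan-3-one
Product: 17 (5R)-7-(3,4-dihydroxy-5-methoxyphenyl)-5-hydroxy-1-(4-hydroxy-3-methoxyphenyl)heptan-3-one
Conditions: H2 (1 atm), 10% Pd/C, EtOAc/MeOH, rt
Reagents that add atoms: none
Why: catalytic hydrogenolysis of the three aryl benzyl ethers under neutral conditions, to which the aliphatic ketone, the non-benzylic secondary alcohol, the aryl methyl ethers and the C5 configuration are inert.

**Compound list**

1 | eugenol (4-allyl-2-methoxyphenol) | C=CCc1ccc(O)c(OC)c1 | starting material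
2 | 4-allyl-1-(benzyloxy)-2-methoxybenzene | C=CCc1ccc(OCc2ccccc2)c(OC)c1 | intermediate
3 | 3-[4-(benzyloxy)-3-methoxyphenyl]propan-1-ol | OCCCc1ccc(OCc2ccccc2)c(OC)c1 | intermediate
4 | 3-[4-(benzyloxy)-3-methoxyphenyl]propanal | O=CCCc1ccc(OCc2ccccc2)c(OC)c1 | intermediate
5 | 2-[2-(4-benzyloxy-3-methoxyphenyl)ethyl]-1,3-dithiane | COc1cc(CCC2SCCCS2)ccc1OCc1ccccc1 | intermediate
6 | 5-hydroxyvanillin (3,4-dihydroxy-5-methoxybenzaldehyde) | COc1cc(C=O)cc(O)c1O | starting material
7 | 3,4-bis(benzyloxy)-5-methoxybenzaldehyde | COc1cc(C=O)cc(OCc2ccccc2)c1OCc1ccccc1 | intermediate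
8 | [3,4-bis(benzyloxy)-5-methoxyphenyl]methanol | COc1cc(CO)cc(OCc2ccccc2)c1OCc1ccccc1 | intermediate
9 | 1,2-bis(benzyloxy)-5-(chloromethyl)-3-methoxybenzene | COc1cc(CCl)cc(OCc2ccccc2)c1OCc1ccccc1 | intermediate
10 | 3,4-bis(benzyloxy)-5-methoxybenzylmagnesium chloride | COc1cc(C[Mg]Cl)cc(OCc2ccccc2)c1OCc1ccccc1 | intermediate
11 | (S)-epichlorohydrin [(2S)-2-(chloromethyl)oxirane] | ClC[C@@H]1CO1 | starting material
12 | 2-[2-(4-benzyloxy-3-methoxyphenyl)ethyl]-2-lithio-1,3-dithiane | COc1cc(CCC2([Li])SCCCS2)ccc1OCc1ccccc1 | intermediate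
13 | lithium (2S)-1-{2-[2-(4-benzyloxy-3-methoxyphenyl)ethyl]-1,3-dithian-2-yl}-3-chloropropan-2-olate | COc1cc(CCC2(C[C@H]([O-])CCl)SCCCS2)ccc1OCc1ccccc1.[Li+] | intermediate
14 | 2-[2-(4-benzyloxy-3-methoxyphenyl)ethyl]-2-{[(2S)-oxiran-2-yl]methyl}-1,3-dithiane | COc1cc(CCC2(C[C@H]3CO3)SCCCS2)ccc1OCc1ccccc1 | intermediate
15 | (2R)-1-{2-[2-(4-benzyloxy-3-methoxyphenyl)ethyl]-1,3-dithian-2-yl}-4-[3,4-bis(benzyloxy)-5-methoxyphenyl]butan-2-ol | COc1cc(CCC2(SCCCS2)C[C@H](O)CCc2cc(OCc3ccccc3)c(OCc3ccccc3)c(OC)c2)ccc1OCc1ccccc1 | intermediate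
16 | (5R)-1-(4-benzyloxy-3-methoxyphenyl)-7-[3,4-bis(benzyloxy)-5-methoxyphenyl]-5-hydroxyheptan-3-one | COc1cc(CCC(=O)C[C@H](O)CCc2cc(OCc3ccccc3)c(OCc3ccccc3)c(OC)c2)ccc1OCc1ccccc1 | intermediate
17 | (5R)-7-(3,4-dihydroxy-5-methoxyphenyl)-5-hydroxy-1-(4-hydroxy-3-methoxyphenyl)heptan-3-one | COc1cc(CCC(=O)C[C@H](O)CCc2cc(O)c(O)c(OC)c2)ccc1O | target

**Step count**

Total step count: 11.
Longest linear sequence: 7 steps (steps 1–4, 9, 10, 11 from eugenol; the branch from 5-hydroxyvanillin, steps 5–8, 9, 10, 11, is equally long).

**Steps most likely to fail, with fallbacks**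

1. Step 9. The risks are:
   - incomplete or misdirected metalation of 5 (competing lithiation at a benzylic O–CH2 position);
   - partial direct displacement of chloride by the dithiane anion, which would erode the enantiomeric purity;
   - incomplete re-closure to the epoxide before the Grignard reagent is added, which would leave chlorohydrin and consume reagent.

   Fallback: the two epoxide openings are run in the reverse order and on isolated intermediates, setting out from Grignard reagent 10 and returning to the route at 15. Reagent 10 with catalytic CuI in THF at −40 °C should open commercial (R)-epichlorohydrin (ClC[C@H]1CO1) at its epoxide methylene to give (2R)-4-[3,4-bis(benzyloxy)-5-methoxyphenyl]-1-chlorobutan-2-ol F1. NaOH in aqueous THF should close it to (2R)-2-{2-[3,4-bis(benzyloxy)-5-methoxyphenyl]ethyl}oxirane F2, which is purified. Lithiated dithiane 12 (from 5 and n-BuLi, THF, −30 °C) should then open F2 at its methylene carbon to give 15. The enantiomeric epichlorohydrin is needed because its chloromethyl carbon now becomes C4 and its epoxide methylene becomes C6.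

2. Step 8. The risk is Wurtz-type homocoupling of the electron-rich benzylic chloride on the magnesium surface, which would leave too little organometallic reagent.

   Fallback: the benzylic carbanion is replaced by a sulfone-stabilised one, setting out from chloride 9 and returning at 15. Sodium benzenesulfinate in DMF at 60 °C should convert 9 into 1,2-bis(benzyloxy)-3-methoxy-5-[(phenylsulfonyl)methyl]benzene F3. Epoxide 14 is isolated by working up step 9 before the Grignard addition. Lithiation of F3 (n-BuLi, THF, −78 °C) and addition of 14 (−78 → 0 °C, with BF3·OEt2 if the opening is slow) should give (2R,4RS)-1-{2-[2-(4-benzyloxy-3-methoxyphenyl)ethyl]-1,3-dithian-2-yl}-4-[3,4-bis(benzyloxy)-5-methoxyphenyl]-4-(phenylsulfonyl)butan-2-ol F4 as a mixture of epimers at the sulfonyl carbon. Reductive desulfonylation (Mg, MeOH, rt) should then give 15.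

3. Step 10. The risk is slow hydrolysis of the 2,2-dialkyl dithiane, with dehydration or retro-aldol cleavage of the β-hydroxy ketone as it is unveiled.

   Fallback: the carbinol is protected before unmasking, so that a stronger thiophilic reagent can be used, setting out from 15 and returning at 16. TBSOTf and 2,6-lutidine in CH2Cl2 at 0 °C should give tert-butyl{[(2R)-1-{2-[2-(4-benzyloxy-3-methoxyphenyl)ethyl]-1,3-dithian-2-yl}-4-[3,4-bis(benzyloxy)-5-methoxyphenyl]butan-2-yl]oxy}dimethylsilane F5. Hg(ClO4)2 and CaCO3 in THF/H2O at 0 °C should release (5R)-1-(4-benzyloxy-3-methoxyphenyl)-7-[3,4-bis(benzyloxy)-5-methoxyphenyl]-5-[(tert-butyldimethylsilyl)oxy]heptan-3-one F6. HF·pyridine in THF at 0 °C should then remove the silyl ether to give 16.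

**Further compounds**

F1 | step 9 | (2R)-4-[3,4-bis(benzyloxy)-5-methoxyphenyl]-1-chlorobutan-2-ol | COc1cc(CC[C@@H](O)CCl)cc(OCc2ccccc2)c1OCc1ccccc1
F2 | step 9 | (2R)-2-{2-[3,4-bis(benzyloxy)-5-methoxyphenyl]ethyl}oxirane | COc1cc(CC[C@@H]2CO2)cc(OCc2ccccc2)c1OCc1ccccc1
F3 | step 8 | 1,2-bis(benzyloxy)-3-methoxy-5-[(phenylsulfonyl)methyl]benzene | COc1cc(CS(=O)(=O)c2ccccc2)cc(OCc2ccccc2)c1OCc1ccccc1
F4 | step 8 | (2R,4RS)-1-{2-[2-(4-benzyloxy-3-methoxyphenyl)ethyl]-1,3-dithian-2-yl}-4-[3,4-bis(benzyloxy)-5-methoxyphenyl]-4-(phenylsulfonyl)butan-2-ol | COc1cc(CCC2(SCCCS2)C[C@H](O)CC(c2cc(OCc3ccccc3)c(OCc3ccccc3)c(OC)c2)S(=O)(=O)c2ccccc2)ccc1OCc1ccccc1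
F5 | step 10 | tert-butyl{[(2R)-1-{2-[2-(4-benzyloxy-3-methoxyphenyl)ethyl]-1,3-dithian-2-yl}-4-[3,4-bis(benzyloxy)-5-methoxyphenyl]butan-2-yl]oxy}dimethylsilane | COc1cc(CCC2(SCCCS2)C[C@H](O[Si](C)(C)C(C)(C)C)CCc2cc(OCc3ccccc3)c(OCc3ccccc3)c(OC)c2)ccc1OCc1ccccc1
F6 | step 10 | (5R)-1-(4-benzyloxy-3-methoxyphenyl)-7-[3,4-bis(benzyloxy)-5-methoxyphenyl]-5-[(tert-butyldimethylsilyl)oxy]heptan-3-one | COc1cc(CCC(=O)C[C@H](O[Si](C)(C)C(C)(C)C)CCc2cc(OCc3ccccc3)c(OCc3ccccc3)c(OC)c2)ccc1OCc1ccccc1
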